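## Retrosynthetic overview
1. The 5,8-hydroquinone is revealed last: target ⇐ ring-A p-quinone ⇐ the para-dimethoxy pair (C5/C8) of 3,5,7,8,2',3',4'-heptamethoxyflavone.
2. Key disconnection C2–C1': ring B is attached to a finished chromone. Both partners are electrophiles (C2 is the β-enone, carbonyl-level enol-ether carbon; the other is an aryl C–Br carbon). C2 is therefore inverted by zincation to an α-alkoxyvinyl-metal, a masked acyl anion and β-acylvinyl anion. Its "mask" is ring C itself and is never removed.
3. 3-Methoxychromone ⇐ one-carbon closure (C2 from DMF-DMA) of a 2-hydroxy-ω-methoxyacetophenone that already carries the 3-OMe.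
4. That ketone ⇐ Friedel–Crafts acylation with in-flask ortho-demethylation of 1,2,3,5-tetramethoxybenzene.
5. Ring order: ring A is bought, ring C is closed in step 2, and ring B (bought) is attached in step 3.

Assumption: the target SMILES has no stereocentre, no stereogenic double bond and no stable axis. The compound is achiral, so no enantiocontrol is needed. Compounds 1 and 6 are taken as catalogue chemicals.

## Route

Step 1
Reactants: 1 1,2,3,5-tetramethoxybenzene
Product: 3 1-(2-hydroxy-3,4,6-trimethoxyphenyl)-2-methoxyethan-1-one, via tetramethoxyphenyl ketone 2 (not isolated)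
Conditions: MeOCH2COCl (1.1 equiv), AlCl3 (2.5 equiv), Et2O, 0 °C to reflux; then ice, 1 M HCl
Reagents that add atoms: methoxyacetyl chloride, COCC(=O)Cl
Why: Friedel–Crafts acylation at one of the two equivalent free positions of the very electron-rich arene, followed in the same flask by chelate-assisted AlCl3 cleavage of the more crowded ortho-OMe (the one buttressed by a neighbouring OMe), gives the hydrogen-bonded 2-hydroxy ketone with the ring-A pattern of a 5,7,8-trioxygenated flavone; no stereocentre is formed.

Step 2
Reactants: 3 1-(2-hydroxy-3,4,6-trimethoxyphenyl)-2-methoxyethan-1-one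
Product: 5 3,5,7,8-tetramethoxy-4H-chromen-4-one, via enaminone 4 (not isolated)
Conditions: DMF-DMA (3 equiv), toluene, 110 °C; evaporate; AcOH, 80 °C
Reagents that add atoms: N,N-dimethylformamide dimethyl acetal (DMF-DMA), COC(OC)N(C)C
Why: Enaminone chromone synthesis, in which the methoxy-activated CH2 condenses with the amide acetal and the ortho-phenol then closes ring C by addition–elimination with loss of dimethylamine, leaves C2–H free and the 3-OMe in place; no stereocentre is formed.

Step 3
Reactants: 5 3,5,7,8-tetramethoxy-4H-chromen-4-one; 6 1-bromo-2,3,4-trimethoxybenzene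
Product: 8 3,5,7,8,2',3',4'-heptamethoxyflavone, via bis(chromon-2-yl)zinc 7 (not isolated)
Conditions: (TMP)2Zn·2MgCl2·2LiCl (0.6 equiv, TMP = 2,2,6,6-tetramethylpiperidin-1-yl), THF, −20 °C to rt; then 6, Pd(OAc)2 (2 mol %), SPhos (4 mol %), 50 °C
Reagents that add atoms: none
Why: Deprotonative zincation with a TMP-zinc base followed by Negishi cross-coupling: C2–H is the only ring-C proton, is flanked by O1 and the coordinating 3-OMe and is acidified by MgCl2 on the C4 carbonyl, so the normally electrophilic C2 becomes a covalent α-alkoxyvinyl-zinc (a masked acyl anion and β-acylvinyl anion, too soft to add to a second chromone) that zerovalent palladium with SPhos joins to the electrophilic C–Br carbon of the hindered bromide; no stereocentre is formed.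

Step 4
Reactants: 8 3,5,7,8,2',3',4'-heptamethoxyflavone
Product: 10 5,8-dihydroxy-3,7,2',3',4'-pentamethoxyflavone (target), via flavone-5,8-quinone 9 (not isolated)
Conditions: (NH4)2Ce(NO3)6 (2.2 equiv), MeCN–H2O 2:1, 0 °C, 20 min; then aq Na2S2O4, EtOAc, rt, under N2
Reagents that add atoms: water, O
Why: Oxidative demethylation by tetravalent cerium acts on the only 1,4-dimethoxy pair in the molecule (C5/C8; ring B has none and the 3-OMe sits on an electron-poor enone) to give the p-quinone, and dithionite reduction turns it into the 5,8-hydroquinone with the 7-OMe untouched; no stereocentre is formed.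

## Compound list
1 | 1,2,3,5-tetramethoxybenzene | COc1cc(OC)c(OC)c(OC)c1 | starting material
2 | 2-methoxy-1-(2,3,4,6-tetramethoxyphenyl)ethan-1-one | COCC(=O)c1c(OC)c(OC)c(OC)cc1OC | intermediate
3 | 1-(2-hydroxy-3,4,6-trimethoxyphenyl)-2-methoxyethan-1-one | COCC(=O)c1c(O)c(OC)c(OC)cc1OC | intermediate
4 | (Z)-3-(dimethylamino)-1-(2-hydroxy-3,4,6-trimethoxyphenyl)-2-methoxyprop-2-en-1-one | CN(C)/C=C(\OC)C(=O)c1c(O)c(OC)c(OC)cc1OC | intermediate
5 | 3,5,7,8-tetramethoxy-4H-chromen-4-one | COc1coc2c(OC)c(OC)cc(OC)c2c1=O | intermediate
6 | 1-bromo-2,3,4-trimethoxybenzene | COc1ccc(Br)c(OC)c1OC | starting material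
7 | bis(3,5,7,8-tetramethoxy-4-oxo-4H-chromen-2-yl)zinc (MgCl2/LiCl complex) | COc1c([Zn]c2oc3c(OC)c(OC)cc(OC)c3c(=O)c2OC)oc2c(OC)c(OC)cc(OC)c2c1=O | intermediate
8 | 3,5,7,8-tetramethoxy-2-(2,3,4-trimethoxyphenyl)-4H-chromen-4-one (heptamethoxyflavone) | COc1ccc(-c2oc3c(OC)c(OC)cc(OC)c3c(=O)c2OC)c(OC)c1OC | intermediate
9 | 3,7-dimethoxy-2-(2,3,4-trimethoxyphenyl)-4H-chromene-4,5,8-trione | COC1=CC(=O)C2=C(C1=O)OC(c1ccc(OC)c(OC)c1OC)=C(OC)C2=O | intermediate
10 | 5,8-dihydroxy-3,7-dimethoxy-2-(2,3,4-trimethoxyphenyl)-4H-chromen-4-one | COc1ccc(-c2oc3c(O)c(OC)cc(O)c3c(=O)c2OC)c(OC)c1OC | target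

## Totals and risks
Total step count: 4.
Longest linear sequence: 4 (1 → 3 → 5 → 8 → 10).

**Step 3 is the most exposed.** The many Lewis-basic oxygens of 5 may tie up the base. Zinc reagent 7 and bromide 6 are both ortho-substituted and electron-rich, so oxidative addition and transmetalation can be slow, and 5 may simply be recovered after protonation.
- The fallback sets out from 7, which is quenched with I2 to give 2-iodo-3,5,7,8-tetramethoxy-4H-chromen-4-one F1. This is an isolable vinylogous acyl iodide that undergoes fast oxidative addition.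
- The roles in the coupling are then exchanged. A Suzuki–Miyaura reaction of F1 with commercial (2,3,4-trimethoxyphenyl)boronic acid (PdCl2(dppf), anhydrous K3PO4, toluene, 90 °C) comes back to the route at 8.
- The C2 anion remains the species that functionalises the chromone.

**Step 1 is second.** Under AlCl3, methoxyacetyl chloride can lose CO to give a methoxymethyl cation, which leads to chloromethylation or diarylmethanes. The aluminium chelate may also cleave the 6-OMe or the side-chain OMe.
- The fallback sets out from 1 and acylates it without any Lewis acid, using the mixed anhydride of methoxyacetic acid and (CF3CO)2O (CH2Cl2, 0 °C to rt). This gives ketone 2, now isolated.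
- A separate, colder chelation-controlled demethylation (BCl3 1.1 equiv, CH2Cl2, −78 to 0 °C) comes back to the route at 3.
- New compounds on this detour: none F0.

**Step 4 is third.** Tetravalent cerium may nitrate or oxidise ring B, or hydrolyse the 7-OMe of the quinone.
- The fallback sets out from 8. BCl3 (1.1 equiv, CH2Cl2, −78 to 0 °C) removes only the carbonyl-chelated 5-O-methyl group to give 5-hydroxy-3,7,8-trimethoxy-2-(2,3,4-trimethoxyphenyl)-4H-chromen-4-one F2.
- The resulting para-methoxyphenol is oxidised by the milder two-electron oxidant PhI(OAc)2 (MeCN–H2O, 0 °C). This comes back to the route at quinone 9, which is reduced with Na2S2O4 as before.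

## Further compounds
F1 | step 3 | 2-iodo-3,5,7,8-tetramethoxy-4H-chromen-4-one | COc1c(I)oc2c(OC)c(OC)cc(OC)c2c1=O
F0 | step 1 | none | none
F2 | step 4 | 5-hydroxy-3,7,8-trimethoxy-2-(2,3,4-trimethoxyphenyl)-4H-chromen-4-one | COc1ccc(-c2oc3c(OC)c(OC)cc(O)c3c(=O)c2OC)c(OC)c1OC
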